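**Plan**

1. Retrosynthesis first removes the two acetates, then cuts the trisubstituted C2=C3 bond of the (Z)-butene-1,4-diol as a metathesis bond. This works because each alkene carbon carries a CH2O group and the two are cis: one silicon atom can bridge the two oxygens, so that Si, two O, two CH2 and the two alkene carbons form a seven-membered 1,3,2-dioxasilepine, a ring that can only hold a Z alkene.
2. The open bis-ether is cut at both Si–O bonds (allyl alcohol, i-Pr2SiCl2, a C19 2-methylene alcohol), and that alcohol at the CH2–CH2 bond next to the methylene unit (dilithiated methallyl alcohol plus a C15 allylic bromide).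
3. The bromide goes back through its alcohol and the E-enoate (C=C cut, phosphonoacetate olefination) to dihydro-α-ionone and α-ionone.
4. Forward, the chain is joined linearly (C13 → C15 → C19), the silicon tether is attached, the only new ring (seven-membered, temporary) is closed by metathesis, silicon is removed and the diol is acetylated; the cyclohexene ring is present from the start.
5. The single stereocentre (ring C1, S) comes from racemic α-ionone by resolution (one α-ionol diastereomer through its crystalline 4-nitrobenzoate, then lipase acetylation) and is not touched afterwards; the E chain alkene comes from the olefination, the Z alkene from the ring.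

Key step: step 13

Assumption: of the two racemic α-ionol diastereomers, the (6S*,9R*) pair (ionone numbering: C6 ring carbon, C9 carbinol carbon) is taken to be the one whose 4-nitrobenzoate crystallises; if the other pair crystallised, the (6S) series would be collected in step 4 as the unacylated alcohol and step 5 would fall away.

**Route**

Step 1
Reactants: 1 racemic α-ionone
Product: 2 α-ionol as the mixture of all four stereoisomers
Conditions: NaBH4, CeCl3·7H2O, MeOH, 0 °C
Reagents that add atoms: none
Why: Luche reduction delivers hydride 1,2 to the enone carbonyl only, and the uncontrolled new carbinol centre is accepted because the next three steps sort the stereoisomers.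

Step 2
Reactants: 2 α-ionol (four stereoisomers)
Product: 3 (2R*,3E)-4-[(1S*)-2,6,6-trimethylcyclohex-2-en-1-yl]but-3-en-2-yl 4-nitrobenzoate (racemic single diastereomer)
Conditions: 4-O2NC6H4COCl, pyridine, CH2Cl2, 0 °C to rt; fractional crystallisation from hexane
Reagents that add atoms: 4-nitrobenzoyl chloride, O=C(Cl)c1ccc(cc1)[N+](=O)[O-]
Why: Pyridine-mediated acylation of a secondary alcohol by an acid chloride is routine, and the 4-nitrobenzoate is chosen as a crystalline derivative from which fractional crystallisation should deliver one racemic diastereomer.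

Step 3
Reactants: 3 racemic (6S*,9R*) 4-nitrobenzoate
Product: 4 (2R*,3E)-4-[(1S*)-2,6,6-trimethylcyclohex-2-en-1-yl]but-3-en-2-ol (racemic single diastereomer)
Conditions: K2CO3, MeOH, rt
Reagents that add atoms: none
Why: Base-catalysed transesterification of the activated aryl ester with methanol frees the allylic alcohol without touching either stereocentre.

Step 4
Reactants: 4 racemic (6S*,9R*)-α-ionol
Product: 5 (2R,3E)-4-[(1S)-2,6,6-trimethylcyclohex-2-en-1-yl]but-3-en-2-yl acetate
Conditions: lipase PS (Burkholderia cepacia), vinyl acetate, t-BuOMe, rt, stopped near half conversion; chromatography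
Reagents that add atoms: vinyl acetate, CC(=O)OC=C
Why: In this lipase kinetic resolution by irreversible transesterification the enzyme acylates the (R)-configured methyl carbinol much faster than its mirror image, so within one racemic diastereomer the acetate should hold only the (6S,9R) enantiomer, the ring centre being selected through its fixed relation to C9.

Step 5
Reactants: 5 (6S,9R)-α-ionyl acetate
Product: 6 (2R,3E)-4-[(1S)-2,6,6-trimethylcyclohex-2-en-1-yl]but-3-en-2-ol
Conditions: K2CO3, MeOH, rt
Reagents that add atoms: none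
Why: Mild methanolysis of the acetate returns the enantiopure allylic alcohol with both centres unchanged.

Step 6
Reactants: 6 (6S,9R)-α-ionol
Product: 7 (S)-α-ionone, (3E)-4-[(1S)-2,6,6-trimethylcyclohex-2-en-1-yl]but-3-en-2-one
Conditions: MnO2, CH2Cl2, rt
Reagents that add atoms: none
Why: MnO2 oxidises allylic alcohols under neutral heterogeneous conditions, erasing the auxiliary carbinol centre while the ring centre, which could only epimerise through a dienolate, stays intact in the absence of base.

Step 7
Reactants: 7 (S)-α-ionone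
Product: 9 4-[(1S)-2,6,6-trimethylcyclohex-2-en-1-yl]butan-2-one, via triethylsilyl enol ether 8 (not isolated)
Conditions: Et3SiH, RhCl(PPh3)3 (cat.), toluene, 50 °C; then K2CO3, MeOH, rt
Reagents that add atoms: none
Why: Rhodium-catalysed 1,4-hydrosilylation of the enone with a monohydrosilane gives the silyl enol ether, whose methanolysis leaves the saturated ketone, while the hindered trisubstituted ring alkene is not hydrosilylated and the neutral conditions spare the allylic ring centre.

Step 8
Reactants: 9 (S)-dihydro-α-ionone
Product: 10 ethyl (2E)-3-methyl-5-[(1S)-2,6,6-trimethylcyclohex-2-en-1-yl]pent-2-enoate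
Conditions: (EtO)2P(O)CH2CO2Et, NaH, THF, 0 °C to reflux; chromatography to remove the (2Z) isomer
Reagents that add atoms: triethyl phosphonoacetate, CCOC(=O)CP(=O)(OCC)OCC
Why: Horner–Wadsworth–Emmons olefination of a methyl ketone with a stabilised phosphonate anion favours the enoate whose ester lies trans to the larger alkyl chain, and the minor Z isomer expected beside it is separable on silica.

Step 9
Reactants: 10 ethyl (2E)-enoate
Product: 11 (2E)-3-methyl-5-[(1S)-2,6,6-trimethylcyclohex-2-en-1-yl]pent-2-en-1-ol
Conditions: i-Bu2AlH, CH2Cl2, −78 to 0 °C; aqueous potassium sodium tartrate work-up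
Reagents that add atoms: none
Why: i-Bu2AlH reduces α,β-unsaturated esters by 1,2-addition to the allylic alcohol without touching the alkenes or their geometry.

Step 10
Reactants: 11 (2E)-allylic alcohol
Product: 12 (6S)-6-[(3E)-5-bromo-3-methylpent-3-en-1-yl]-1,5,5-trimethylcyclohex-1-ene
Conditions: CBr4, PPh3, CH2Cl2, 0 °C
Reagents that add atoms: tetrabromomethane, BrC(Br)(Br)Br
Why: The Appel reaction converts the primary allylic alcohol into the bromide by SN2 displacement of an alkoxyphosphonium ion under neutral conditions, which avoids allylic transposition and E/Z scrambling.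

Step 11
Reactants: 12 (E)-allylic bromide; 13 2-methylprop-2-en-1-ol
Product: 15 (5E)-6-methyl-2-methylidene-8-[(1S)-2,6,6-trimethylcyclohex-2-en-1-yl]oct-5-en-1-ol, via dilithiated 2-methylprop-2-en-1-ol 14 (not isolated)
Conditions: 13, n-BuLi (2 equiv per 13), TMEDA, Et2O–hexane, 0 °C to rt; then 12, THF, −78 °C to rt; H2O quench
Reagents that add atoms: none
Why: Double deprotonation of methallyl alcohol (O–H, then the allylic methyl with TMEDA assistance) gives an alkoxide-allyllithium dianion whose carbon terminus displaces the primary allylic bromide by SN2, a known C-alkylation of this dianion that forms the CH2–CH2 bond.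

Step 12
Reactants: 15 2-methylene alcohol; 16 prop-2-en-1-ol; 17 dichlorodi(propan-2-yl)silane
Product: 19 {[(5E)-6-methyl-2-methylidene-8-[(1S)-2,6,6-trimethylcyclohex-2-en-1-yl]oct-5-en-1-yl]oxy}(prop-2-en-1-yloxy)di(propan-2-yl)silane, via chloro(prop-2-en-1-yloxy)di(propan-2-yl)silane 18 (not isolated)
Conditions: 17, Et3N, CH2Cl2, 0 °C, slow addition of 16; then 15, imidazole, rt
Reagents that add atoms: none
Why: The two isopropyl groups slow the second substitution at silicon enough that one chloride can be replaced by allyl alcohol and the remaining Si–Cl by alcohol 15 under imidazole catalysis, the usual stepwise silylation route to mixed silaketals.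

Step 13
Reactants: 19 mixed diisopropylsilylene bis-ether
Product: 20 5-[(3E)-4-methyl-6-[(1S)-2,6,6-trimethylcyclohex-2-en-1-yl]hex-3-en-1-yl]-2,2-di(propan-2-yl)-4,7-dihydro-1,3,2-dioxasilepine
Conditions: (H2IMes)(PCy3)Cl2Ru=CHPh (second-generation Grubbs catalyst, 5 mol %), CH2Cl2, high dilution, reflux, argon sparge
Reagents that add atoms: none
Why: Phosphine loss from the ruthenium benzylidene gives the 14-electron alkylidene, which exchanges with the monosubstituted allyl ether to place ruthenium on the allyl terminus; this alkylidene adds across the tethered 1,1-disubstituted alkene in a [2+2] step, and cycloreversion of the ruthenacyclobutane forms the ring C=C and Ru=CH2, which re-enters the cycle with release of ethene. The closest known reaction type is the temporary silicon-tethered ring-closing metathesis of bis(alkenyloxy)silanes to 4,7-dihydro-1,3,2-dioxasilepines, including closures that give a trisubstituted ring alkene. The one ring formed is the seven-membered silaketal, closed by C=C bond formation between the two alkene carbons with the new alkene endocyclic. No stereocentre is created, and the alkene geometry is fixed as Z because a seven-membered ring cannot hold an E alkene, which places the two CH2O groups cis. The step needs site selectivity for the two terminal alkenes, and this is secured by their lower substitution and by ring size, since engaging the trisubstituted chain alkene would require a ten-membered ring and the ring alkene is trisubstituted and flanked by a quaternary carbon. High dilution and the two isopropyl groups on silicon, which press the two arms together, should hold back intermolecular dimerisation at the allyl ether.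

Step 14
Reactants: 20 dioxasilepine
Product: 21 (2Z)-2-[(3E)-4-methyl-6-[(1S)-2,6,6-trimethylcyclohex-2-en-1-yl]hex-3-en-1-yl]but-2-ene-1,4-diol
Conditions: HF·pyridine, pyridine, THF, 0 °C to rt
Reagents that add atoms: none
Why: Fluoride-driven cleavage of both Si–O bonds, pulled by the strong Si–F bond and buffered by excess pyridine, frees the diol without acid-induced cyclisation to a dihydrofuran and with the Z geometry retained.

Step 15
Reactants: 21 (Z)-diol
Product: 22 (2Z)-2-[(3E)-4-methyl-6-[(1S)-2,6,6-trimethylcyclohex-2-en-1-yl]hex-3-en-1-yl]but-2-ene-1,4-diyl diacetate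
Conditions: Ac2O, pyridine, DMAP (cat.), CH2Cl2, 0 °C to rt
Reagents that add atoms: acetic anhydride, CC(=O)OC(C)=O
Why: DMAP-catalysed acylation esterifies both primary allylic alcohols under conditions that affect neither alkene geometry nor the ring centre.

**Compound list**

1 | racemic α-ionone, (3E)-4-(2,6,6-trimethylcyclohex-2-en-1-yl)but-3-en-2-one | CC(=O)/C=C/C1C(C)=CCCC1(C)C | starting material
2 | α-ionol, (3E)-4-(2,6,6-trimethylcyclohex-2-en-1-yl)but-3-en-2-ol, all four stereoisomers | CC(O)/C=C/C1C(C)=CCCC1(C)C | intermediate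
3 | (2R*,3E)-4-[(1S*)-2,6,6-trimethylcyclohex-2-en-1-yl]but-3-en-2-yl 4-nitrobenzoate, racemate, one enantiomer drawn | C[C@@H](OC(=O)c1ccc(cc1)[N+](=O)[O-])/C=C/[C@@H]1C(C)=CCCC1(C)C | intermediate
4 | (2R*,3E)-4-[(1S*)-2,6,6-trimethylcyclohex-2-en-1-yl]but-3-en-2-ol, racemate, one enantiomer drawn | C[C@@H](O)/C=C/[C@@H]1C(C)=CCCC1(C)C | intermediate
5 | (2R,3E)-4-[(1S)-2,6,6-trimethylcyclohex-2-en-1-yl]but-3-en-2-yl acetate | C[C@@H](OC(C)=O)/C=C/[C@@H]1C(C)=CCCC1(C)C | intermediate
6 | (2R,3E)-4-[(1S)-2,6,6-trimethylcyclohex-2-en-1-yl]but-3-en-2-ol, single enantiomer | C[C@@H](O)/C=C/[C@@H]1C(C)=CCCC1(C)C | intermediate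
7 | (S)-α-ionone, (3E)-4-[(1S)-2,6,6-trimethylcyclohex-2-en-1-yl]but-3-en-2-one | CC(=O)/C=C/[C@@H]1C(C)=CCCC1(C)C | intermediate
8 | triethyl({4-[(1S)-2,6,6-trimethylcyclohex-2-en-1-yl]but-2-en-2-yl}oxy)silane, E/Z mixture | CC(=CC[C@@H]1C(C)=CCCC1(C)C)O[Si](CC)(CC)CC | intermediate
9 | 4-[(1S)-2,6,6-trimethylcyclohex-2-en-1-yl]butan-2-one | CC(=O)CC[C@@H]1C(C)=CCCC1(C)C | intermediate
10 | ethyl (2E)-3-methyl-5-[(1S)-2,6,6-trimethylcyclohex-2-en-1-yl]pent-2-enoate | CCOC(=O)/C=C(\C)CC[C@@H]1C(C)=CCCC1(C)C | intermediate
11 | (2E)-3-methyl-5-[(1S)-2,6,6-trimethylcyclohex-2-en-1-yl]pent-2-en-1-ol | OC/C=C(\C)CC[C@@H]1C(C)=CCCC1(C)C | intermediate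
12 | (6S)-6-[(3E)-5-bromo-3-methylpent-3-en-1-yl]-1,5,5-trimethylcyclohex-1-ene | BrC/C=C(\C)CC[C@@H]1C(C)=CCCC1(C)C | intermediate
13 | 2-methylprop-2-en-1-ol | CC(=C)CO | starting material
14 | dilithiated 2-methylprop-2-en-1-ol, lithium 2-(lithiomethyl)prop-2-en-1-olate | [Li+].[Li+].[CH2-]C(=C)C[O-] | intermediate
15 | (5E)-6-methyl-2-methylidene-8-[(1S)-2,6,6-trimethylcyclohex-2-en-1-yl]oct-5-en-1-ol | OCC(=C)CC/C=C(\C)CC[C@@H]1C(C)=CCCC1(C)C | intermediate
16 | prop-2-en-1-ol | C=CCO | starting material
17 | dichlorodi(propan-2-yl)silane | CC(C)[Si](Cl)(Cl)C(C)C | starting material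
18 | chloro(prop-2-en-1-yloxy)di(propan-2-yl)silane | C=CCO[Si](Cl)(C(C)C)C(C)C | intermediate
19 | {[(5E)-6-methyl-2-methylidene-8-[(1S)-2,6,6-trimethylcyclohex-2-en-1-yl]oct-5-en-1-yl]oxy}(prop-2-en-1-yloxy)di(propan-2-yl)silane | C=CCO[Si](C(C)C)(C(C)C)OCC(=C)CC/C=C(\C)CC[C@@H]1C(C)=CCCC1(C)C | intermediate
20 | 5-[(3E)-4-methyl-6-[(1S)-2,6,6-trimethylcyclohex-2-en-1-yl]hex-3-en-1-yl]-2,2-di(propan-2-yl)-4,7-dihydro-1,3,2-dioxasilepine | CC(C)[Si]1(C(C)C)OC/C=C(/CC/C=C(\C)CC[C@@H]2C(C)=CCCC2(C)C)CO1 | intermediate
21 | (2Z)-2-[(3E)-4-methyl-6-[(1S)-2,6,6-trimethylcyclohex-2-en-1-yl]hex-3-en-1-yl]but-2-ene-1,4-diol | OC/C=C(/CC/C=C(\C)CC[C@@H]1C(C)=CCCC1(C)C)CO | intermediate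
22 | (2Z)-2-[(3E)-4-methyl-6-[(1S)-2,6,6-trimethylcyclohex-2-en-1-yl]hex-3-en-1-yl]but-2-ene-1,4-diyl diacetate | CC(=O)OC/C=C(/CC/C=C(\C)CC[C@@H]1C(C)=CCCC1(C)C)COC(C)=O | target

**Count and risks**

Total step count: 15. Longest linear sequence: 15 steps, from 1 to 22; 13, 16 and 17 enter as bought materials.

Steps most likely to fail:

Step 13. The ruthenium alkylidene formed at the allyl ether may close only slowly onto the 1,1-disubstituted alkene, so that intermolecular dimerisation at the allyl ether or ruthenium-hydride-induced alkene migration takes over. The fallback avoids metathesis and holds the Z geometry in a five-membered lactone instead. It sets out from alcohol 11. Oxidation with MnO2 would give (2E)-3-methyl-5-[(1S)-2,6,6-trimethylcyclohex-2-en-1-yl]pent-2-enal F1. Wittig methylenation with Ph3P=CH2 (from Ph3PCH3Br and n-BuLi) would give (6S)-1,5,5-trimethyl-6-[(3E)-3-methylhexa-3,5-dien-1-yl]cyclohex-1-ene F2. Hydroboration of its terminal vinyl group with 9-BBN would give 9-[(3E)-4-methyl-6-[(1S)-2,6,6-trimethylcyclohex-2-en-1-yl]hex-3-en-1-yl]-9-borabicyclo[3.3.1]nonane F3, which is used without isolation. A B-alkyl Suzuki–Miyaura coupling of F3 with bought 4-bromofuran-2(5H)-one (PdCl2(dppf), AsPh3, Cs2CO3, DMF–THF–H2O, rt) would give 4-[(3E)-4-methyl-6-[(1S)-2,6,6-trimethylcyclohex-2-en-1-yl]hex-3-en-1-yl]furan-2(5H)-one F4. Reduction of the lactone with excess i-Bu2AlH then opens it to the Z-diol, and the route is rejoined at 21.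

Step 11. The strongly basic dianion may attack the allylic bromide in the SN2′ sense, react through oxygen, or cause elimination, and dianion formation itself may stay incomplete. The fallback builds the same carbon skeleton with a stabilised enolate and sets out from bromide 12. Alkylation of ethyl acetoacetate (NaOEt, EtOH) would give ethyl (4E)-2-acetyl-5-methyl-7-[(1S)-2,6,6-trimethylcyclohex-2-en-1-yl]hept-4-enoate F5. Saponification and decarboxylation (aqueous NaOH, then acidification and warming) would give (5E)-6-methyl-8-[(1S)-2,6,6-trimethylcyclohex-2-en-1-yl]oct-5-en-2-one F6. Corey–Chaykovsky methylenation with dimethylsulfonium methylide (Me3SI, n-BuLi, THF) would give 2-methyl-2-[(3E)-4-methyl-6-[(1S)-2,6,6-trimethylcyclohex-2-en-1-yl]hex-3-en-1-yl]oxirane F7. Base-induced isomerisation of this epoxide with diethylaluminium 2,2,6,6-tetramethylpiperidide, which removes a proton preferentially from the methyl group, would then give the 2-methylene alcohol, and the route is rejoined at 15.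

Step 2. The two racemic diastereomers may separate incompletely on crystallisation, and any carry-over would show up after the lipase step as lowered enantiomeric purity at the ring centre. The fallback resolves the ketone itself through a diastereomeric derivative and sets out from racemic ketone 1. Condensation with menthyl carbazate (enantiomer chosen to deliver the (S)-ketone; AcOH cat., EtOH) and fractional crystallisation of the hydrazones would give menthyl 2-{(3E)-4-[(1S)-2,6,6-trimethylcyclohex-2-en-1-yl]but-3-en-2-ylidene}hydrazine-1-carboxylate F8. Hydrolytic release of the ketone (aqueous oxalic acid, steam distillation) then rejoins the route at 7.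

**Further compounds**

F1 | step 13 | (2E)-3-methyl-5-[(1S)-2,6,6-trimethylcyclohex-2-en-1-yl]pent-2-enal | O=C/C=C(\C)CC[C@@H]1C(C)=CCCC1(C)C
F2 | step 13 | (6S)-1,5,5-trimethyl-6-[(3E)-3-methylhexa-3,5-dien-1-yl]cyclohex-1-ene | C=C/C=C(\C)CC[C@@H]1C(C)=CCCC1(C)C
F3 | step 13 | 9-[(3E)-4-methyl-6-[(1S)-2,6,6-trimethylcyclohex-2-en-1-yl]hex-3-en-1-yl]-9-borabicyclo[3.3.1]nonane | C1CCC2CCCC1B2CC/C=C(\C)CC[C@@H]1C(C)=CCCC1(C)C
F4 | step 13 | 4-[(3E)-4-methyl-6-[(1S)-2,6,6-trimethylcyclohex-2-en-1-yl]hex-3-en-1-yl]furan-2(5H)-one | O=C1C=C(CC/C=C(\C)CC[C@@H]2C(C)=CCCC2(C)C)CO1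
F5 | step 11 | ethyl (4E)-2-acetyl-5-methyl-7-[(1S)-2,6,6-trimethylcyclohex-2-en-1-yl]hept-4-enoate, both epimers at C2 | CCOC(=O)C(C(C)=O)C/C=C(\C)CC[C@@H]1C(C)=CCCC1(C)C
F6 | step 11 | (5E)-6-methyl-8-[(1S)-2,6,6-trimethylcyclohex-2-en-1-yl]oct-5-en-2-one | CC(=O)CC/C=C(\C)CC[C@@H]1C(C)=CCCC1(C)C
F7 | step 11 | 2-methyl-2-[(3E)-4-methyl-6-[(1S)-2,6,6-trimethylcyclohex-2-en-1-yl]hex-3-en-1-yl]oxirane, both epimers at the oxirane carbon | CC1(CC/C=C(\C)CC[C@@H]2C(C)=CCCC2(C)C)CO1
F8 | step 2 | menthyl 2-{(3E)-4-[(1S)-2,6,6-trimethylcyclohex-2-en-1-yl]but-3-en-2-ylidene}hydrazine-1-carboxylate, configuration of the menthyl group not encoded in the SMILES | CC1CCC(C(C1)OC(=O)NN=C(C)/C=C/[C@@H]2C(C)=CCCC2(C)C)C(C)C
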